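## Retrosynthetic overview

1. The target (2,3-cis, 2S,3R) comes from its 2,3-trans C3 epimer by C3 deprotonation and kinetic protonation; C2 (S) is taken from the trans isomer, which is separated as a shikimate-derived diastereomer.
2. The dihydrofuran ring comes from a ring-opened α-aryl caffeoyl shikimate (salvianolic acid E type): it tautomerises to the p-quinone methide, which the neighbouring phenol traps, as proposed for the plant.
3. The ring-opened ester comes from shikimic acid 3,4-acetonide and a 3-arylidene-2-coumaranone; the lactone is the acyl donor, so esterification sets free the cyclising phenol.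
4. The arylidene coumaranone comes from 3,4-dihydroxybenzaldehyde and a coumaranone made from 2,3-dimethoxyphenylacetic acid (C–H olefination with tert-butyl acrylate, then BBr3). The C8–C2′ bond (C7/C8 = future C2/C3; primed = ring B, the future benzofuran arene) is thus fixed by connectivity, because flask oxidations of caffeates couple 8–5′ and 8–O–4′.
5. Ring order: temporary lactone ring (step 2), opened (step 6), dihydrofuran ring (step 7); the cyclohexene ring and both arenes are bought.

Assumption: the SMILES is read literally, i.e. a 2,3-cis (2S,3R) dihydrobenzofuran whose C3 carboxyl is esterified with O5 of natural (3R,4S,5R)-shikimic acid.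

## Route

Step 1
Reactants: 1 2-(2,3-dimethoxyphenyl)acetic acid; 2 tert-butyl acrylate
Product: 3 2-{6-[(E)-3-tert-butoxy-3-oxoprop-1-enyl]-2,3-dimethoxyphenyl}acetic acid
Conditions: Pd(OAc)2 (5 mol %), N-acetyl-L-isoleucine (10 mol %), KHCO3 (2 equiv), O2 (1 atm), t-AmylOH, 90 °C; then aq. HCl
Reagents that add atoms: none
Why: Carboxylate-directed ortho C–H olefination by divalent palladium (oxidative Heck, Fujiwara–Moritani type, accelerated by the N-acyl amino acid ligand); C6 is the only free ortho position and β-hydride elimination gives the E alkene, so the acrylate/CH2CO2H/O/O pattern of ring B is fixed here.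

Step 2
Reactants: 3 2-{6-[(E)-3-tert-butoxy-3-oxoprop-1-enyl]-2,3-dimethoxyphenyl}acetic acid
Product: 5 (E)-3-(7-hydroxy-2-oxo-2,3-dihydro-1-benzofuran-4-yl)prop-2-enoic acid, via hydroxy acid 4 (not isolated)
Conditions: BBr3 (6 equiv), CH2Cl2, −78 °C → rt; H2O; then TsOH (cat.), toluene–dioxane, reflux
Reagents that add atoms: none
Why: BBr3 ether cleavage removes both methyl ethers and the tert-butyl ester, and acid-catalysed lactonisation of 4 can only use the hydroxyl next to the CH2CO2H arm, giving the 2-coumaranone and leaving the other hydroxyl as the future 7-OH; no stereocentre is formed.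

Step 3
Reactants: 5 (E)-3-(7-hydroxy-2-oxo-2,3-dihydro-1-benzofuran-4-yl)prop-2-enoic acid; 6 3,4-dihydroxybenzaldehyde
Product: 7 (E)-3-[(3Z)-3-(3,4-dihydroxybenzylidene)-7-hydroxy-2-oxo-2,3-dihydro-1-benzofuran-4-yl]prop-2-enoic acid
Conditions: TsOH (cat.), AcOH, 80 °C
Reagents that add atoms: none
Why: Knoevenagel (aldol) condensation at the C3 methylene of the 2-coumaranone, a carbon acid whose enol is an aromatic 2-hydroxybenzofuran; the Z alkene (aryl turned away from the C4 side chain) is expected, but its geometry is erased in step 7.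

Step 4
Reactants: 7 (E)-3-[(3Z)-3-(3,4-dihydroxybenzylidene)-7-hydroxy-2-oxo-2,3-dihydro-1-benzofuran-4-yl]prop-2-enoic acid
Product: 9 (E)-3-[(3Z)-3-[3,4-bis(tert-butyldimethylsilyloxy)benzylidene]-7-(tert-butyldimethylsilyloxy)-2-oxo-2,3-dihydro-1-benzofuran-4-yl]prop-2-enoic acid, via tetrasilyl compound 8 (not isolated)
Conditions: TBSCl (5 equiv), imidazole, DMF, rt; then AcOH–THF–H2O, rt
Reagents that add atoms: tert-butyldimethylsilyl chloride, CC(C)(C)[Si](C)(C)Cl
Why: Silyl ether formation masks the three phenols so that no conjugated phenoxide can deactivate the lactone carbonyl in step 6, and the silyl ester of 8 is hydrolysed selectively by dilute acetic acid, which leaves aryl silyl ethers and the lactone intact.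

Step 5
Reactants: 10 (−)-shikimic acid
Product: 11 3,4-O-isopropylidene shikimic acid
Conditions: Me2C(OMe)2, TsOH (cat.), acetone, rt
Reagents that add atoms: 2,2-dimethoxypropane, COC(C)(C)OC
Why: Acid-catalysed transketalisation; only the cis-3,4-diol can form a cis-fused dioxolane, so O5–H stays free and the three shikimate stereocentres are carried over unchanged.

Step 6
Reactants: 9 (E)-3-[(3Z)-3-[3,4-bis(tert-butyldimethylsilyloxy)benzylidene]-7-(tert-butyldimethylsilyloxy)-2-oxo-2,3-dihydro-1-benzofuran-4-yl]prop-2-enoic acid; 11 3,4-O-isopropylidene shikimic acid (1.5 equiv)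
Product: 12 5-O-{(Z)-2-[6-((E)-2-carboxyvinyl)-3-(tert-butyldimethylsilyloxy)-2-hydroxyphenyl]-3-[3,4-bis(tert-butyldimethylsilyloxy)phenyl]acryloyl}-3,4-O-isopropylidene shikimic acid
Conditions: LiN(SiMe3)2 (4 equiv), THF–DMPU, −78 → −20 °C; then AcOH
Reagents that add atoms: none
Why: Transesterification by acyl substitution at an aryl lactone: the C5 alkoxide of the dianion of 11 attacks the lactone carbonyl and the ring oxygen leaves as a phenoxide (about six pKa units downhill from the alkoxide), so one step installs the shikimate ester and unmasks the phenol that will close the dihydrofuran; no stereocentre is created.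

Step 7
Reactants: 12 5-O-{(Z)-2-[6-((E)-2-carboxyvinyl)-3-(tert-butyldimethylsilyloxy)-2-hydroxyphenyl]-3-[3,4-bis(tert-butyldimethylsilyloxy)phenyl]acryloyl}-3,4-O-isopropylidene shikimic acid
Product: 15 5-O-{[(2S,3S)-4-((E)-2-carboxyvinyl)-2-(3,4-dihydroxyphenyl)-7-hydroxy-2,3-dihydro-1-benzofuran-3-yl]carbonyl}shikimic acid (2,3-trans), via free ring-opened ester 13 (not isolated), via quinone methide 14 (not isolated)
Conditions: 48% aq. HF, MeCN, rt; then CF3CO2H–CH2Cl2–H2O (50:50:1, 0.01 M), 0 °C → rt; preparative HPLC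
Reagents that add atoms: none
Why: Proposed new method: after removal of the silyl ethers and the acetonide, the 4-hydroxycinnamate unit of 13 is protonated at C8 (α to the ester, assisted by the para hydroxyl) to the p-quinone methide 14, the electrophile invoked in the biosynthesis, and the adjacent ring-B phenol closes the dihydrofuran by 5-exo oxa-1,6-addition, trans by thermodynamic control because the C2–O bond re-ionises in CF3CO2H; the remote shikimate does not bias C2/C3, so 15 (2S,3S) is separated by HPLC from the equally formed (2R,3R) trans diastereomer, which is put back into the same acid to re-equilibrate; the closest known reactions are the acid-mediated cyclisation of 4′-hydroxy-2-hydroxystilbenes to 2-aryl-2,3-dihydrobenzofurans and the CF3CO2H-mediated addition of phenols to the β-carbon of 4-hydroxycinnamic acids.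

Step 8
Reactants: 15 5-O-{[(2S,3S)-4-((E)-2-carboxyvinyl)-2-(3,4-dihydroxyphenyl)-7-hydroxy-2,3-dihydro-1-benzofuran-3-yl]carbonyl}shikimic acid
Product: 19 5-O-{[(2S,3R)-4-((E)-2-carboxyvinyl)-2-(3,4-dihydroxyphenyl)-7-hydroxy-2,3-dihydro-1-benzofuran-3-yl]carbonyl}shikimic acid (2,3-cis; CNP0312618.1), via heptakis-TMS ether 16 (not isolated), via silyl ketene acetal 17 (not isolated), via cis heptakis-TMS ether 18 (not isolated)
Conditions: (Me3Si)2NH, Me3SiCl (cat.), MeCN, 60 °C, evaporate; LiN(iPr)2 (1.5 equiv), Me3SiCl, THF, −78 °C; pivalic acid, −78 → −40 °C; aq. citric acid, MeOH, 0 °C; preparative HPLC (0.1% HCO2H)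
Reagents that add atoms: none
Why: Deprotonation followed by kinetic protonation (Zimmerman-type ketonisation of an ester enol derivative): transient per-trimethylsilylation removes the seven acidic protons, LiN(iPr)2 under internal Me3SiCl quench converts the most acidic C–H (C3, benzylic and α to the ester) into the planar silyl ketene acetal 17 before the enolate can expel the C2 aryloxide, and the bulky acid delivers H to C3 from the face opposite the C2 aryl group, so the ester ends up cis to the aryl (3R) while C2 (S) is untouched; dilute acid then strips every silyl group.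

## Compound list

1 | 2-(2,3-dimethoxyphenyl)acetic acid | COc1cccc(CC(=O)O)c1OC | starting material
2 | tert-butyl acrylate | C=CC(=O)OC(C)(C)C | starting material
3 | 2-{6-[(E)-3-tert-butoxy-3-oxoprop-1-enyl]-2,3-dimethoxyphenyl}acetic acid | COc1ccc(/C=C/C(=O)OC(C)(C)C)c(CC(=O)O)c1OC | intermediate
4 | (E)-3-[2-(carboxymethyl)-3,4-dihydroxyphenyl]prop-2-enoic acid | O=C(O)/C=C/c1ccc(O)c(O)c1CC(=O)O | intermediate (not isolated)
5 | (E)-3-(7-hydroxy-2-oxo-2,3-dihydro-1-benzofuran-4-yl)prop-2-enoic acid | O=C(O)/C=C/c1ccc(O)c2OC(=O)Cc12 | intermediate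
6 | 3,4-dihydroxybenzaldehyde | O=Cc1ccc(O)c(O)c1 | starting material
7 | (E)-3-[(3Z)-3-(3,4-dihydroxybenzylidene)-7-hydroxy-2-oxo-2,3-dihydro-1-benzofuran-4-yl]prop-2-enoic acid | O=C(O)/C=C/c1ccc(O)c2OC(=O)/C(=C\c3ccc(O)c(O)c3)c12 | intermediate
8 | tert-butyldimethylsilyl ester of 9 (tetrasilyl compound) | CC(C)(C)[Si](C)(C)OC(=O)/C=C/c1ccc(O[Si](C)(C)C(C)(C)C)c2OC(=O)/C(=C\c3ccc(O[Si](C)(C)C(C)(C)C)c(O[Si](C)(C)C(C)(C)C)c3)c12 | intermediate (not isolated)
9 | (E)-3-[(3Z)-3-[3,4-bis(tert-butyldimethylsilyloxy)benzylidene]-7-(tert-butyldimethylsilyloxy)-2-oxo-2,3-dihydro-1-benzofuran-4-yl]prop-2-enoic acid | O=C(O)/C=C/c1ccc(O[Si](C)(C)C(C)(C)C)c2OC(=O)/C(=C\c3ccc(O[Si](C)(C)C(C)(C)C)c(O[Si](C)(C)C(C)(C)C)c3)c12 | intermediate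
10 | (−)-shikimic acid, (3R,4S,5R) | O[C@@H]1CC(C(=O)O)=C[C@@H](O)[C@H]1O | starting material
11 | 3,4-O-isopropylidene shikimic acid (O5–H free) | O[C@@H]1CC(C(=O)O)=C[C@H]2OC(C)(C)O[C@@H]12 | intermediate
12 | 5-O-{(Z)-2-[6-((E)-2-carboxyvinyl)-3-(tert-butyldimethylsilyloxy)-2-hydroxyphenyl]-3-[3,4-bis(tert-butyldimethylsilyloxy)phenyl]acryloyl}-3,4-O-isopropylidene shikimic acid | O=C(O)/C=C/c1ccc(O[Si](C)(C)C(C)(C)C)c(O)c1/C(C(=O)O[C@@H]1CC(C(=O)O)=C[C@H]2OC(C)(C)O[C@@H]12)=C/c1ccc(O[Si](C)(C)C(C)(C)C)c(O[Si](C)(C)C(C)(C)C)c1 | intermediate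
13 | 5-O-{(Z)-2-[6-((E)-2-carboxyvinyl)-2,3-dihydroxyphenyl]-3-(3,4-dihydroxyphenyl)acryloyl}shikimic acid | O=C(O)/C=C/c1ccc(O)c(O)c1/C(C(=O)O[C@@H]1CC(C(=O)O)=C[C@@H](O)[C@H]1O)=C/c1ccc(O)c(O)c1 | intermediate (not isolated)
14 | 5-O-{2-[6-((E)-2-carboxyvinyl)-2,3-dihydroxyphenyl]-3-(3-hydroxy-4-oxocyclohexa-2,5-dien-1-ylidene)propanoyl}shikimic acid (p-quinone methide, both C8 epimers) | O=C(O)/C=C/c1ccc(O)c(O)c1C(C(=O)O[C@@H]1CC(C(=O)O)=C[C@@H](O)[C@H]1O)C=C1C=CC(=O)C(O)=C1 | intermediate (not isolated)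
15 | 5-O-{[(2S,3S)-4-((E)-2-carboxyvinyl)-2-(3,4-dihydroxyphenyl)-7-hydroxy-2,3-dihydro-1-benzofuran-3-yl]carbonyl}shikimic acid (2,3-trans) | O=C(O)/C=C/c1ccc(O)c2c1[C@H](C(=O)O[C@@H]1CC(C(=O)O)=C[C@@H](O)[C@H]1O)[C@@H](c1ccc(O)c(O)c1)O2 | intermediate
16 | heptakis(trimethylsilyl) derivative of 15 (two silyl esters, five silyl ethers) | C[Si](C)(C)OC(=O)/C=C/c1ccc(O[Si](C)(C)C)c2c1[C@H](C(=O)O[C@@H]1CC(C(=O)O[Si](C)(C)C)=C[C@@H](O[Si](C)(C)C)[C@H]1O[Si](C)(C)C)[C@@H](c1ccc(O[Si](C)(C)C)c(O[Si](C)(C)C)c1)O2 | intermediate (not isolated)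
17 | C3 silyl ketene acetal of 16 (eight trimethylsilyl groups; C3 planar, C2 configuration unchanged) | C[Si](C)(C)OC(=O)/C=C/c1ccc(O[Si](C)(C)C)c2c1C(=C(O[Si](C)(C)C)O[C@@H]1CC(C(=O)O[Si](C)(C)C)=C[C@@H](O[Si](C)(C)C)[C@H]1O[Si](C)(C)C)[C@@H](c1ccc(O[Si](C)(C)C)c(O[Si](C)(C)C)c1)O2 | intermediate (not isolated)
18 | heptakis(trimethylsilyl) derivative of 19 (2S,3R, 2,3-cis) | C[Si](C)(C)OC(=O)/C=C/c1ccc(O[Si](C)(C)C)c2c1[C@@H](C(=O)O[C@@H]1CC(C(=O)O[Si](C)(C)C)=C[C@@H](O[Si](C)(C)C)[C@H]1O[Si](C)(C)C)[C@@H](c1ccc(O[Si](C)(C)C)c(O[Si](C)(C)C)c1)O2 | intermediate (not isolated)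
19 | 5-O-{[(2S,3R)-4-((E)-2-carboxyvinyl)-2-(3,4-dihydroxyphenyl)-7-hydroxy-2,3-dihydro-1-benzofuran-3-yl]carbonyl}shikimic acid (2,3-cis) | O=C(O)/C=C/c1ccc(O)c2c1[C@@H](C(=O)O[C@@H]1CC(C(=O)O)=C[C@@H](O)[C@H]1O)[C@@H](c1ccc(O)c(O)c1)O2 | target

## Step count and risks

Total step count: 8. Longest linear sequence: 7 steps (1, 2, 3, 4, 6, 7, 8 from compound 1); step 5 is a one-step side branch.

Most likely to fail, first: step 7. Protonation at C8 may be slow, the equilibrium between 13 and the closed ring may not favour closure, and 13 may relactonise to 7 with loss of shikimic acid. The acid also gives no control of C2: about half of the cyclised material is the unwanted (2R,3R) trans diastereomer, which is removed by HPLC and returned to the CF3CO2H conditions to re-equilibrate through 14 and 13. The fallback sets out from 9 and comes back at 14, reaching the quinone methide by oxidation instead of protonation. LiBH(sec-Bu)3 reduces the arylidene lactone of 9 in a conjugate sense (the acrylate is protected as its carboxylate) to the 3-(3,4-bis-silyloxybenzyl)-2-coumaranone F1. Acyl transfer to 11 (DMAP, NEt3) opens this non-conjugated lactone to the saturated ring-opened ester F2, and aq. HF followed by aq. CF3CO2H frees the saturated hexahydroxy ester F3. One equivalent of Ag2O then dehydrogenates the more electron-rich 4-alkylcatechol ring A of F3 irreversibly to quinone methide 14, which cyclises to 15 as in step 7 without strong acid.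

Second: step 8. The enolate or ketene acetal may lose the C2 aryloxide (ring opening), deprotonation may compete at the allylic positions of the shikimate, or protonation may be unselective. The change is contra-thermodynamic, so 19 must be kept away from base and strong acid afterwards. The fallback sets out from 12 and comes back at 19, setting C3 during ring closure instead of afterwards. With ring A silylated the quinone methide path is shut. Cs2CO3 (slightly more than the two equivalents needed for the two acids) lets the ring-B phenoxide add 5-endo to the acrylate. This is the microscopic reverse of the known base-induced ring opening of such esters, so the closure competes with its own reversal and is stopped at low conversion with recycling of 12. The ester enolate is protonated by a phenol from the face away from the new C2 aryl group, giving the cis-configured silylated acetonide F4 (separated from its other cis diastereomer). Aq. HF and then dilute HCl, with no CF3CO2H, give 19.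

Third: step 6. The hindered secondary alkoxide may attack silicon, add at the benzylidene carbon, or fail to open the conjugated lactone; migration of the silyl group onto the new neighbouring phenoxide would be harmless, because step 7 removes every silyl group. The fallback sets out from 9 and comes back at 13, replacing alkoxide attack by thiophilic activation. LiSEt opens the lactone and TBSCl traps the freed phenoxide, giving the S-ethyl thioester F5. AgOSO2CF3 in the presence of 11 transfers the acyl group to O5 (thioester-to-ester acyl transfer promoted by monovalent silver), giving the tetrasilylated ring-opened shikimate ester F6. The deprotection stage of step 7 (aq. HF, then CF3CO2H) converts F6 into 13.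

## Further compounds

F1 | step 7 | (E)-3-[3-[3,4-bis(tert-butyldimethylsilyloxy)benzyl]-7-(tert-butyldimethylsilyloxy)-2-oxo-2,3-dihydro-1-benzofuran-4-yl]prop-2-enoic acid (racemic at C3) | O=C(O)/C=C/c1ccc(O[Si](C)(C)C(C)(C)C)c2OC(=O)C(Cc3ccc(O[Si](C)(C)C(C)(C)C)c(O[Si](C)(C)C(C)(C)C)c3)c12
F2 | step 7 | 5-O-{2-[6-((E)-2-carboxyvinyl)-3-(tert-butyldimethylsilyloxy)-2-hydroxyphenyl]-3-[3,4-bis(tert-butyldimethylsilyloxy)phenyl]propanoyl}-3,4-O-isopropylidene shikimic acid (both C8 epimers) | O=C(O)/C=C/c1ccc(O[Si](C)(C)C(C)(C)C)c(O)c1C(Cc1ccc(O[Si](C)(C)C(C)(C)C)c(O[Si](C)(C)C(C)(C)C)c1)C(=O)O[C@@H]1CC(C(=O)O)=C[C@H]2OC(C)(C)O[C@@H]12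
F3 | step 7 | 5-O-{2-[6-((E)-2-carboxyvinyl)-2,3-dihydroxyphenyl]-3-(3,4-dihydroxyphenyl)propanoyl}shikimic acid (both C8 epimers) | O=C(O)/C=C/c1ccc(O)c(O)c1C(Cc1ccc(O)c(O)c1)C(=O)O[C@@H]1CC(C(=O)O)=C[C@@H](O)[C@H]1O
F4 | step 8 | 5-O-{[(2S,3R)-4-((E)-2-carboxyvinyl)-2-[3,4-bis(tert-butyldimethylsilyloxy)phenyl]-7-(tert-butyldimethylsilyloxy)-2,3-dihydro-1-benzofuran-3-yl]carbonyl}-3,4-O-isopropylidene shikimic acid (2,3-cis) | O=C(O)/C=C/c1ccc(O[Si](C)(C)C(C)(C)C)c2c1[C@@H](C(=O)O[C@@H]1CC(C(=O)O)=C[C@H]3OC(C)(C)O[C@@H]13)[C@@H](c1ccc(O[Si](C)(C)C(C)(C)C)c(O[Si](C)(C)C(C)(C)C)c1)O2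
F5 | step 6 | S-ethyl (Z)-2-[6-((E)-2-carboxyvinyl)-2,3-bis(tert-butyldimethylsilyloxy)phenyl]-3-[3,4-bis(tert-butyldimethylsilyloxy)phenyl]prop-2-enethioate | O=C(O)/C=C/c1ccc(O[Si](C)(C)C(C)(C)C)c(O[Si](C)(C)C(C)(C)C)c1/C(C(=O)SCC)=C/c1ccc(O[Si](C)(C)C(C)(C)C)c(O[Si](C)(C)C(C)(C)C)c1
F6 | step 6 | 2-O-silylated analogue of 12 (four tert-butyldimethylsilyl ethers, acetonide) | O=C(O)/C=C/c1ccc(O[Si](C)(C)C(C)(C)C)c(O[Si](C)(C)C(C)(C)C)c1/C(C(=O)O[C@@H]1CC(C(=O)O)=C[C@H]2OC(C)(C)O[C@@H]12)=C/c1ccc(O[Si](C)(C)C(C)(C)C)c(O[Si](C)(C)C(C)(C)C)c1
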